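**Plan**

1. Feature: on the six-membered ring (C5–C10) the quaternary C10 carries a vinyl group (C1=C2) and the adjacent C5 an isopropenyl group (C4 with C3 and C15). Read together, C1–C2–C3–C4 is one four-carbon chain lacking only its C2–C3 bond, i.e. an opened cyclobutene that was fused across C5–C10.
2. Retrosynthetic cuts, in order: C8–O ester; lactone (C11=C13, C7–C11, C6–O back to a C6 ketone); C8–O back to an enone; C15 methyl back to an ester; C2–C3 re-closed; last C10–C1 and C5–C4, giving 3-methylcyclohex-2-enone and methyl cyclobut-1-enecarboxylate.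
3. Forward ring order: the cyclobutane C10–C1–C4–C5 is built by photocycloaddition, fused to the six- and the four-membered ring; heat opens both four-membered rings; the lactone ring is closed onto C6; the side-chain ester is attached last.
4. Stereochemistry: C10 by separating (2R,3R)-butanediol ketal diastereomers after the thermolysis; C8 by ligand-controlled copper-catalysed borylation; C7 and C5 by equilibration beside the C6 ketone; C6 by thermodynamically controlled reduction; side-chain alkene geometry by syn-hydrostannation locked in a dioxepine ring.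
5. Convention: α is the ring face of the C10 vinyl group, β that of the C10 methyl group (target: 6α-O, 8α-O, 5β-isopropenyl, 7β-C11).

Key step: step 3

Assumption: the enantiomer of the bisphosphine in step 12 is chosen so that it places boron on the α face of C8; the sense has to be confirmed on 19.

**Route**

Step 1
Reactants: 1 ethyl 1-bromocyclobutane-1-carboxylate
Product: 2 cyclobut-1-ene-1-carboxylic acid
Conditions: KOH, PhMe, reflux; then aq. HCl, 0 °C
Reagents that add atoms: potassium hydroxide, [K+].[OH-]
Why: E2 dehydrobromination of the tertiary α-bromo ester and saponification in the same pot give the strained enoic acid as its potassium salt, which is set free on acidification.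

Step 2
Reactants: 2 cyclobut-1-ene-1-carboxylic acid
Product: 3 methyl cyclobut-1-ene-1-carboxylate
Conditions: MeI, K2CO3, DMF, 0 °C → rt
Reagents that add atoms: iodomethane, CI
Why: SN2 O-alkylation of the carboxylate gives the methyl ester without exposing the polymerisable cyclobutene enoate to acid.

Step 3
Reactants: 3 methyl cyclobut-1-ene-1-carboxylate; 4 3-methylcyclohex-2-en-1-one
Product: 5 rac-methyl 1-methyl-7-oxotricyclo[4.4.0.0^2,5]decane-5-carboxylate (head-to-head cis-anti-cis adduct)
Conditions: hν (medium-pressure Hg lamp, Pyrex, λ > 300 nm), CH2Cl2, 0 °C, 3 in excess; then basic Al2O3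
Reagents that add atoms: none
Why: Only the enone absorbs above 300 nm, and its triplet adds to the ground-state cyclobutene ester through a 1,4-diradical (enone–alkene [2+2] photocycloaddition; the closest known case is the addition of simple cyclobut-1-enecarboxylates to cyclohexenones). The cyclobutane C10–C1–C4–C5 closes in two stages: first a bond to the unsubstituted alkene carbon C1, leaving an ester-stabilised radical at C4, then radical–radical collapse to the four-membered ring. The head-to-head orientation (ester carbon C4 on the enone α-carbon C5), which the later isopropenyl group requires, is secured by the acceptor character of the alkene. The 4/4 fusion is cis for geometric reasons and the 6/4 fusion is cis after any trans-fused adduct has epimerised at C5 on basic alumina. The outer cyclobutane lies anti to the six-membered ring because that approach is the less hindered one, so C10, C5, C1 and C4 are fixed relative to one another. The absolute sense is not controlled (5 is racemic), which is accepted because C5 and C10 may become trigonal in step 5 and the resolution is therefore placed there.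

Step 4
Reactants: 5 rac-methyl 1-methyl-7-oxotricyclo[4.4.0.0^2,5]decane-5-carboxylate; 6 (2R,3R)-butane-2,3-diol
Product: 7 (2R,3R)-butane-2,3-diyl ketal of 5 (pair of diastereomers, one from each antipode of the core)
Conditions: p-TsOH (cat.), PhH, reflux, azeotropic removal of water
Reagents that add atoms: none
Why: Acid-catalysed ketalisation protects C6 for the hydride and Mitsunobu steps and, because the diol is enantiopure and C2-symmetric, turns the two core antipodes into diastereomers without creating a stereocentre at the spiro carbon.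

Step 5
Reactants: 7 (2R,3R)-butane-2,3-diyl ketal of 5
Product: 8 methyl 2-[(2R,3R,6R,7R)-7-ethenyl-2,3,7-trimethyl-1,4-dioxaspiro[4.5]decan-6-yl]prop-2-enoate
Conditions: PhMe (degassed, base-washed glass), sealed tube, 190 °C; then chromatographic separation of the two diastereomers
Reagents that add atoms: none
Why: Heat cleaves the strained bicyclo[2.2.0]hexane (C1–C4 first, then either C2–C3 directly or C5–C10 to a cyclodeca-1(10),4-diene that re-closes by Cope rearrangement), so the C10 vinyl group and the C5 acrylate should emerge cis (both α), as the cis ring fusion and a chair transition state of the (E,Z)-diene dictate; the (2R,3R)-dioxolane makes the 10R and 10S products diastereomers, and the 10R isomer is isolated by chromatography.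

Step 6
Reactants: 8 methyl 2-[(2R,3R,6R,7R)-7-ethenyl-2,3,7-trimethyl-1,4-dioxaspiro[4.5]decan-6-yl]prop-2-enoate
Product: 9 2-[(2R,3R,6R,7R)-7-ethenyl-2,3,7-trimethyl-1,4-dioxaspiro[4.5]decan-6-yl]prop-2-en-1-ol
Conditions: iBu2AlH (2.5 equiv), CH2Cl2, −78 °C; aq. potassium sodium tartrate
Reagents that add atoms: none
Why: iBu2AlH reduces the α-substituted acrylate in a 1,2 sense to the allylic alcohol (ester reduction) while the ketal keeps C6 out of the reaction.

Step 7
Reactants: 9 2-[(2R,3R,6R,7R)-7-ethenyl-2,3,7-trimethyl-1,4-dioxaspiro[4.5]decan-6-yl]prop-2-en-1-ol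
Product: 12 (2R,3R,6S,7R)-7-ethenyl-2,3,7-trimethyl-6-(prop-1-en-2-yl)-1,4-dioxaspiro[4.5]decane, via sulfonylhydrazine adduct 10 (not isolated), via allylic diazene 11 (not isolated)
Conditions: 2-O2NC6H4SO2NHNH2, PPh3, DEAD, THF, −30 → 23 °C
Reagents that add atoms: none
Why: Mitsunobu displacement of the primary allylic hydroxyl by the sulfonylhydrazide, loss of sulfinic acid and retro-ene extrusion of N2 from the allylic diazene replace OH by H with allylic transposition (reductive allylic transposition), which for this 2-substituted allyl alcohol gives the isopropenyl group whichever terminus receives the hydrogen.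

Step 8
Reactants: 12 (2R,3R,6S,7R)-7-ethenyl-2,3,7-trimethyl-6-(prop-1-en-2-yl)-1,4-dioxaspiro[4.5]decane
Product: 13 (2S,3R)-3-ethenyl-3-methyl-2-(prop-1-en-2-yl)cyclohexan-1-one (5α-isopropenyl)
Conditions: PPTS, acetone/H2O, 56 °C
Reagents that add atoms: water, O
Why: Weak-acid transketalisation and hydrolysis free the C6 ketone at a proton activity too low to hydrate the isopropenyl group or move it into conjugation; any epimerisation at C5 is harmless because C5 is equilibrated in step 12.

Step 9
Reactants: 13 (2S,3R)-3-ethenyl-3-methyl-2-(prop-1-en-2-yl)cyclohexan-1-one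
Product: 15 (5R,6S)-5-ethenyl-5-methyl-6-(prop-1-en-2-yl)cyclohex-2-en-1-one, via lithium enolate 14 (not isolated)
Conditions: LiN(iPr)2, THF, −78 °C; then PhS(Cl)=NtBu, −78 °C
Reagents that add atoms: none
Why: Kinetic deprotonation takes the unhindered C7 proton, and the enolate is dehydrogenated in the same pot by sulfenylation at C7 and syn-elimination toward C8 (enolate dehydrogenation with a sulfinimidoyl chloride, equivalent to a Saegusa–Ito oxidation); C10 is quaternary, so no other enone can form.

Step 10
Reactants: 15 (5R,6S)-5-ethenyl-5-methyl-6-(prop-1-en-2-yl)cyclohex-2-en-1-one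
Product: 16 (5R,6S)-5-ethenyl-2-iodo-5-methyl-6-(prop-1-en-2-yl)cyclohex-2-en-1-one
Conditions: I2, pyridine, CH2Cl2, 0 °C → rt
Reagents that add atoms: iodine, II
Why: Pyridine-mediated α-iodination of the enone (conjugate addition of pyridine, iodination of the enolate, elimination) is specific for C7 and leaves the isolated alkenes untouched.

Step 11
Reactants: 16 (5R,6S)-5-ethenyl-2-iodo-5-methyl-6-(prop-1-en-2-yl)cyclohex-2-en-1-one; 17 ethyl bromoacetate
Product: 19 ethyl 2-[(4R,5S)-4-ethenyl-4-methyl-6-oxo-5-(prop-1-en-2-yl)cyclohex-1-en-1-yl]acetate, via Reformatsky reagent 18 (not isolated)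
Conditions: 17, Zn, THF, rt; then 16, Pd2(dba)3 (cat.), XPhos (cat.), THF, rt
Reagents that add atoms: none
Why: Negishi coupling of the vinyl iodide with the Reformatsky reagent forms C7–C11 at the position fixed by the iodide, which avoids alkylating a ketone that would have two tertiary α-carbons.

Step 12
Reactants: 19 ethyl 2-[(4R,5S)-4-ethenyl-4-methyl-6-oxo-5-(prop-1-en-2-yl)cyclohex-1-en-1-yl]acetate
Product: 21 ethyl 2-[(1S,3R,4R,6R)-4-ethenyl-4-methyl-2-oxo-3-(prop-1-en-2-yl)-6-(4,4,5,5-tetramethyl-1,3,2-dioxaborolan-2-yl)cyclohexyl]acetate (8α-boryl, 7β-side chain, 5β-isopropenyl), via kinetic boryl ketone 20 (not isolated)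
Conditions: CuCl (5 mol%), NaOtBu (5 mol%), C2-symmetric 2,3-bis(tert-butylmethylphosphino)quinoxaline (6 mol%, antipode chosen for the 8α-boryl product), B2pin2, MeOH, THF, 0 °C → rt (catalyst pre-formed before 19 is added); then DBU (0.3 equiv), rt
Reagents that add atoms: bis(pinacolato)diboron, CC1(C)OB(OC1(C)C)B1OC(C)(C)C(C)(C)O1
Why: Ligand-controlled syn-addition of the copper boryl species to the enone (copper-catalysed enantioselective conjugate borylation, used here for diastereocontrol) places boron on the α face of C8; DBU then equilibrates the two enolisable centres so that the C7 side chain and the C5 isopropenyl group should both become equatorial (7β, 5β) in the chair that keeps the 8α-boryl group equatorial, and a C–B bond, unlike a β-oxygen, cannot be lost by E1cB elimination during this equilibration.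

Step 13
Reactants: 21 ethyl 2-[(1S,3R,4R,6R)-4-ethenyl-4-methyl-2-oxo-3-(prop-1-en-2-yl)-6-(4,4,5,5-tetramethyl-1,3,2-dioxaborolan-2-yl)cyclohexyl]acetate
Product: 23 (3aS,4R,6R,7R,7aR)-6-ethenyl-6-methyl-7-(prop-1-en-2-yl)-4-(4,4,5,5-tetramethyl-1,3,2-dioxaborolan-2-yl)hexahydro-1-benzofuran-2(3H)-one (trans-fused 6α,12-lactone, 8α-boryl), via hydroxy ester 22 (not isolated)
Conditions: SmI2 (2.2 equiv), H2O, Et3N, THF, 0 °C; then PPTS (cat.), PhMe, 60 °C
Reagents that add atoms: none
Why: Electron-transfer reduction with SmI2 and water should give the thermodynamically preferred equatorial 6α-alcohol, as dissolving-metal reductions do for ketones whose axial approach is screened by a syn-axial methyl group (a borohydride would attack from the open α face and give the axial alcohol); the trans-disposed hydroxy ester then closes to the γ-lactone under mild acid while C8 is still masked as boron, so only the 6,12-lactone can form.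

Step 14
Reactants: 23 (3aS,4R,6R,7R,7aR)-6-ethenyl-6-methyl-7-(prop-1-en-2-yl)-4-(4,4,5,5-tetramethyl-1,3,2-dioxaborolan-2-yl)hexahydro-1-benzofuran-2(3H)-one
Product: 24 (3aS,4R,6R,7R,7aS)-6-ethenyl-4-hydroxy-6-methyl-7-(prop-1-en-2-yl)hexahydro-1-benzofuran-2(3H)-one
Conditions: H2O2 (30% aq.), pH 7 phosphate buffer, THF, 0 °C → rt
Reagents that add atoms: hydrogen peroxide, OO
Why: Boronate oxidation proceeds by 1,2-migration from boron to oxygen with retention and unveils the 8α-alcohol at neutral pH, where the lactone neither opens nor migrates to O8.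

Step 15
Reactants: 24 (3aS,4R,6R,7R,7aS)-6-ethenyl-4-hydroxy-6-methyl-7-(prop-1-en-2-yl)hexahydro-1-benzofuran-2(3H)-one
Product: 26 (3aS,4R,6R,7R,7aS)-3-[(dimethylamino)methyl]-6-ethenyl-4-hydroxy-6-methyl-7-(prop-1-en-2-yl)hexahydro-1-benzofuran-2(3H)-one (either configuration at C11), via dilithio lactone enolate 25 (not isolated)
Conditions: LiN(iPr)2 (2.3 equiv), THF, −78 °C; then Me2N=CH2+ I−, −78 → 0 °C
Reagents that add atoms: N,N-dimethylmethyleneiminium iodide, C=[N+](C)C.[I-]
Why: Double deprotonation gives the alkoxide and the lactone enolate, and the Mannich reaction of the enolate with the iminium salt introduces C13 at C11; the configuration at C11 is irrelevant because it becomes trigonal in the next step.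

Step 16
Reactants: 26 (3aS,4R,6R,7R,7aS)-3-[(dimethylamino)methyl]-6-ethenyl-4-hydroxy-6-methyl-7-(prop-1-en-2-yl)hexahydro-1-benzofuran-2(3H)-one
Product: 28 (3aS,4R,6R,7R,7aS)-6-ethenyl-4-hydroxy-6-methyl-3-methylidene-7-(prop-1-en-2-yl)hexahydro-1-benzofuran-2(3H)-one, via ammonium iodide 27 (not isolated)
Conditions: MeI, THF, rt; then NaHCO3 (aq.), CH2Cl2, rt
Reagents that add atoms: none
Why: N-methylation and E1cB loss of trimethylamine from the quaternary salt give the α-methylene lactone (Mannich-base methylenation) without base strong enough to touch the free hydroxyl.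

Step 17
Reactants: 29 but-2-yne-1,4-diol
Product: 30 (E)-2-(tributylstannyl)but-2-ene-1,4-diol
Conditions: Bu3SnH, PdCl2(PPh3)2 (cat.), THF, rt
Reagents that add atoms: tributyltin hydride, CCCC[SnH](CCCC)CCCC
Why: Palladium-catalysed hydrostannation is a syn-addition, so the two hydroxymethyl groups end up cis on the double bond, and the alkyne is symmetrical, so there is no regiochemical question.

Step 18
Reactants: 30 (E)-2-(tributylstannyl)but-2-ene-1,4-diol
Product: 31 tributyl(2,2-dimethyl-4,7-dihydro-1,3-dioxepin-5-yl)stannane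
Conditions: Me2C(OMe)2, PPTS (cat.), CH2Cl2, rt
Reagents that add atoms: 2,2-dimethoxypropane, COC(C)(C)OC
Why: Transketalisation closes the seven-membered acetonide, which only the cis-diol can form and which locks the alkene geometry.

Step 19
Reactants: 31 tributyl(2,2-dimethyl-4,7-dihydro-1,3-dioxepin-5-yl)stannane
Product: 33 2,2-dimethyl-4,7-dihydro-1,3-dioxepine-5-carboxylic acid, via vinyllithium 32 (not isolated)
Conditions: n-BuLi, THF, −78 °C; CO2; then dilute HCl to pH 4, 0 °C
Reagents that add atoms: carbon dioxide, O=C=O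
Why: Tin–lithium exchange gives the ring vinyllithium (β-elimination of alkoxide would need a cyclic allene and does not occur), and carboxylation gives the acid.

Step 20
Reactants: 28 (3aS,4R,6R,7R,7aS)-6-ethenyl-4-hydroxy-6-methyl-3-methylidene-7-(prop-1-en-2-yl)hexahydro-1-benzofuran-2(3H)-one; 33 2,2-dimethyl-4,7-dihydro-1,3-dioxepine-5-carboxylic acid
Product: 35 (3aS,4R,6R,7R,7aS)-6-ethenyl-6-methyl-3-methylidene-2-oxo-7-(prop-1-en-2-yl)octahydro-1-benzofuran-4-yl 2,2-dimethyl-4,7-dihydro-1,3-dioxepine-5-carboxylate, via mixed anhydride 34 (not isolated)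
Conditions: 33, 2,4,6-Cl3C6H2COCl, Et3N, THF, rt; then 28, DMAP, PhMe, rt
Reagents that add atoms: none
Why: Yamaguchi esterification through the mixed anhydride acylates the equatorial C8 alcohol with retention and without conditions that would add to the α-methylene lactone.

Step 21
Reactants: 35 (3aS,4R,6R,7R,7aS)-6-ethenyl-6-methyl-3-methylidene-2-oxo-7-(prop-1-en-2-yl)octahydro-1-benzofuran-4-yl 2,2-dimethyl-4,7-dihydro-1,3-dioxepine-5-carboxylate
Product: 36 (3aS,4R,6R,7R,7aS)-6-ethenyl-6-methyl-3-methylidene-2-oxo-7-(prop-1-en-2-yl)octahydro-1-benzofuran-4-yl (2E)-4-hydroxy-2-(hydroxymethyl)but-2-enoate (CNP0309506.1)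
Conditions: AcOH/H2O/THF (3:1:1), rt
Reagents that add atoms: none
Why: Acetal hydrolysis of the seven-membered acetonide proceeds in aqueous acetic acid, which the ester, the methylene lactone and the isopropenyl group tolerate; the (E)-geometry is already fixed, and the hydroxymethyl group trans to the ester carbonyl cannot lactonise.

**Compound list**

1 | ethyl 1-bromocyclobutane-1-carboxylate | CCOC(=O)C1(Br)CCC1 | starting material
2 | cyclobut-1-ene-1-carboxylic acid | OC(=O)C1=CCC1 | intermediate
3 | methyl cyclobut-1-ene-1-carboxylate | COC(=O)C1=CCC1 | intermediate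
4 | 3-methylcyclohex-2-en-1-one | CC1=CC(=O)CCC1 | starting material
5 | rac-methyl 1-methyl-7-oxotricyclo[4.4.0.0^2,5]decane-5-carboxylate (head-to-head, cis-anti-cis; racemic, drawn as the antipode with the target configuration at C10) | O=C1CCC[C@]2(C)[C@H]3CC[C@@]3(C(=O)OC)[C@H]12 | intermediate
6 | (2R,3R)-butane-2,3-diol | C[C@@H](O)[C@@H](C)O | starting material
7 | (2R,3R)-butane-2,3-diyl ketal of 5 (pair of diastereomers; drawn with the core of 5 as shown, the other has the mirror-image core) | C14(CCC[C@]2(C)[C@H]3CC[C@@]3(C(=O)OC)[C@H]12)O[C@H](C)[C@@H](C)O4 | intermediate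
8 | methyl 2-[(2R,3R,6R,7R)-7-ethenyl-2,3,7-trimethyl-1,4-dioxaspiro[4.5]decan-6-yl]prop-2-enoate | C=C[C@@]1(C)CCCC2(O[C@H](C)[C@@H](C)O2)[C@H]1C(=C)C(=O)OC | intermediate
9 | 2-[(2R,3R,6R,7R)-7-ethenyl-2,3,7-trimethyl-1,4-dioxaspiro[4.5]decan-6-yl]prop-2-en-1-ol | C=C[C@@]1(C)CCCC2(O[C@H](C)[C@@H](C)O2)[C@H]1C(=C)CO | intermediate
10 | N-allyl-N-(2-nitrobenzenesulfonyl)hydrazine from 9 (Mitsunobu adduct) | C=C[C@@]1(C)CCCC2(O[C@H](C)[C@@H](C)O2)[C@H]1C(=C)CN(N)S(=O)(=O)c1ccccc1[N+](=O)[O-] | intermediate
11 | allylic diazene from 10 | C=C[C@@]1(C)CCCC2(O[C@H](C)[C@@H](C)O2)[C@H]1C(=C)CN=N | intermediate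
12 | (2R,3R,6S,7R)-7-ethenyl-2,3,7-trimethyl-6-(prop-1-en-2-yl)-1,4-dioxaspiro[4.5]decane | C=C[C@@]1(C)CCCC2(O[C@H](C)[C@@H](C)O2)[C@H]1C(C)=C | intermediate
13 | (2S,3R)-3-ethenyl-3-methyl-2-(prop-1-en-2-yl)cyclohexan-1-one | C=C[C@@]1(C)CCCC(=O)[C@H]1C(C)=C | intermediate
14 | lithium enolate of 13 (C6=C7) | C=C[C@@]1(C)CCC=C(O[Li])[C@H]1C(C)=C | intermediate
15 | (5R,6S)-5-ethenyl-5-methyl-6-(prop-1-en-2-yl)cyclohex-2-en-1-one | C=C[C@@]1(C)CC=CC(=O)[C@H]1C(C)=C | intermediate
16 | (5R,6S)-5-ethenyl-2-iodo-5-methyl-6-(prop-1-en-2-yl)cyclohex-2-en-1-one | C=C[C@@]1(C)CC=C(I)C(=O)[C@H]1C(C)=C | intermediate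
17 | ethyl bromoacetate | CCOC(=O)CBr | starting material
18 | (2-ethoxy-2-oxoethyl)zinc bromide | CCOC(=O)C[Zn]Br | intermediate
19 | ethyl 2-[(4R,5S)-4-ethenyl-4-methyl-6-oxo-5-(prop-1-en-2-yl)cyclohex-1-en-1-yl]acetate | C=C[C@@]1(C)CC=C(CC(=O)OCC)C(=O)[C@H]1C(C)=C | intermediate
20 | kinetic 8α-boryl ketone (5α-isopropenyl, C7 not yet equilibrated) | C=C[C@@]1(C)C[C@@H](B2OC(C)(C)C(C)(C)O2)C(CC(=O)OCC)C(=O)[C@H]1C(C)=C | intermediate
21 | ethyl 2-[(1S,3R,4R,6R)-4-ethenyl-4-methyl-2-oxo-3-(prop-1-en-2-yl)-6-(4,4,5,5-tetramethyl-1,3,2-dioxaborolan-2-yl)cyclohexyl]acetate | C=C[C@@]1(C)C[C@@H](B2OC(C)(C)C(C)(C)O2)[C@H](CC(=O)OCC)C(=O)[C@@H]1C(C)=C | intermediate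
22 | 6α-hydroxy ester from 21 | C=C[C@@]1(C)C[C@@H](B2OC(C)(C)C(C)(C)O2)[C@H](CC(=O)OCC)[C@@H](O)[C@@H]1C(C)=C | intermediate
23 | (3aS,4R,6R,7R,7aR)-6-ethenyl-6-methyl-7-(prop-1-en-2-yl)-4-(4,4,5,5-tetramethyl-1,3,2-dioxaborolan-2-yl)hexahydro-1-benzofuran-2(3H)-one | C=C[C@@]1(C)C[C@@H](B2OC(C)(C)C(C)(C)O2)[C@@H]2CC(=O)O[C@H]2[C@@H]1C(C)=C | intermediate
24 | (3aS,4R,6R,7R,7aS)-6-ethenyl-4-hydroxy-6-methyl-7-(prop-1-en-2-yl)hexahydro-1-benzofuran-2(3H)-one | C=C[C@@]1(C)C[C@@H](O)[C@@H]2CC(=O)O[C@H]2[C@@H]1C(C)=C | intermediate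
25 | dilithio alkoxide–lactone enolate of 24 | C=C[C@@]1(C)C[C@@H](O[Li])[C@@H]2C=C(O[Li])O[C@H]2[C@@H]1C(C)=C | intermediate
26 | (3aS,4R,6R,7R,7aS)-3-[(dimethylamino)methyl]-6-ethenyl-4-hydroxy-6-methyl-7-(prop-1-en-2-yl)hexahydro-1-benzofuran-2(3H)-one (C11 epimers) | C=C[C@@]1(C)C[C@@H](O)[C@@H]2C(CN(C)C)C(=O)O[C@H]2[C@@H]1C(C)=C | intermediate
27 | trimethylammonium iodide of 26 | C=C[C@@]1(C)C[C@@H](O)[C@@H]2C(C[N+](C)(C)C)C(=O)O[C@H]2[C@@H]1C(C)=C.[I-] | intermediate
28 | (3aS,4R,6R,7R,7aS)-6-ethenyl-4-hydroxy-6-methyl-3-methylidene-7-(prop-1-en-2-yl)hexahydro-1-benzofuran-2(3H)-one | C=C[C@@]1(C)C[C@@H](O)[C@@H]2C(=C)C(=O)O[C@H]2[C@@H]1C(C)=C | intermediate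
29 | but-2-yne-1,4-diol | OCC#CCO | starting material
30 | (E)-2-(tributylstannyl)but-2-ene-1,4-diol | OC/C=C(\CO)[Sn](CCCC)(CCCC)CCCC | intermediate
31 | tributyl(2,2-dimethyl-4,7-dihydro-1,3-dioxepin-5-yl)stannane | CC1(C)OCC=C(CO1)[Sn](CCCC)(CCCC)CCCC | intermediate
32 | (2,2-dimethyl-4,7-dihydro-1,3-dioxepin-5-yl)lithium | CC1(C)OCC=C([Li])CO1 | intermediate
33 | 2,2-dimethyl-4,7-dihydro-1,3-dioxepine-5-carboxylic acid | CC1(C)OCC=C(CO1)C(=O)O | intermediate
34 | mixed anhydride of 33 with 2,4,6-trichlorobenzoic acid | CC1(C)OCC=C(CO1)C(=O)OC(=O)c1c(Cl)cc(Cl)cc1Cl | intermediate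
35 | (3aS,4R,6R,7R,7aS)-6-ethenyl-6-methyl-3-methylidene-2-oxo-7-(prop-1-en-2-yl)octahydro-1-benzofuran-4-yl 2,2-dimethyl-4,7-dihydro-1,3-dioxepine-5-carboxylate | C=C[C@@]1(C)C[C@@H](OC(=O)C2=CCOC(C)(C)OC2)[C@@H]2C(=C)C(=O)O[C@H]2[C@@H]1C(C)=C | intermediate
36 | (3aS,4R,6R,7R,7aS)-6-ethenyl-6-methyl-3-methylidene-2-oxo-7-(prop-1-en-2-yl)octahydro-1-benzofuran-4-yl (2E)-4-hydroxy-2-(hydroxymethyl)but-2-enoate | C=C[C@@]1(C)C[C@@H](OC(=O)/C(=C/CO)CO)[C@@H]2C(=C)C(=O)O[C@H]2[C@@H]1C(=C)C | target

**Step count**

Total: 21 steps. Longest linear sequence: 18 steps (steps 1–16, 20, 21); the side-chain acid takes 3 steps (17–19).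

**The three steps most likely to fail**

Step 12. In the 5α-series the substrate and the ligand may prefer opposite faces of C8, which would lower the facial selectivity of boron delivery. The later equilibration at C5 has only a small thermodynamic driving force and competes with migration of the isopropenyl double bond into conjugation with the ketone. The fallback moves the C5 epimerisation ahead of the C8 step. It sets out from ketone 13: catalytic DBU equilibrates 13 with its 5β-epimer, (2R,3R)-3-ethenyl-3-methyl-2-(prop-1-en-2-yl)cyclohexan-1-one F1, which is separated on AgNO3-impregnated silica while recovered 13 is resubjected. F1 is then taken through the conditions of steps 9 to 11: its lithium enolate F2 is dehydrogenated to the enone F3, iodinated to the iodoenone F4 and coupled with 18 to the enone ester F5. In F5 the C10 methyl group is pseudoaxial on the β face and screens that face at C8, so substrate and ligand act in the same sense. The borylation conditions of step 12 then give the 5β-boryl ketone F6, whose C7 centre alone is adjusted by DBU, and the route is rejoined at 21.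

Step 13. Hydrogen may be delivered under kinetic control from the open α face of C6 (the β face is screened by the syn-axial C10 methyl group), giving the axial 6β-alkoxide, which would close to the cis-fused lactone; reduction of the ester by excess reagent is the second hazard. The fallback replaces electron transfer by reversible hydride transfer. It sets out from 21: Meerwein–Ponndorf–Verley reduction with Al(OiPr)3 in iPrOH at reflux with a trace of acetone equilibrates the C6 alkoxides through the ketone toward the equatorial 6α-alkoxide of 22, which lactonises in the same pot, and the route is rejoined at 23. No new compound is isolated.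

Step 5. The two ketal diastereomers may not separate, and prolonged heating may let the product re-enter the cyclodecadiene manifold and form other C5/C10 isomers. The fallback resolves enantiomers instead of diastereomers and installs the ketal afterwards. It sets out from racemic 5, which is thermolysed without protection (the known racemic sequence) to rac-methyl 2-[(1R*,2R*)-2-ethenyl-2-methyl-6-oxocyclohexyl]prop-2-enoate F7. The enantiomers of F7 are separated by preparative supercritical-fluid chromatography on a cellulose tris(3,5-dimethylphenylcarbamate) phase. The (1R,2R)-enantiomer is ketalised under aprotic conditions with (2R,3R)-2,3-bis(trimethylsilyloxy)butane F8 (made from 6 with Me3SiCl and Et3N) and catalytic Me3SiOTf at −78 °C, which does not move the double bonds, and the route is rejoined at 8.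

Further compounds
F1 | step 12 | (2R,3R)-3-ethenyl-3-methyl-2-(prop-1-en-2-yl)cyclohexan-1-one | C=C[C@@]1(C)CCCC(=O)[C@@H]1C(C)=C
F2 | step 12 | lithium enolate of F1 (C6=C7) | C=C[C@@]1(C)CCC=C(O[Li])[C@@H]1C(C)=C
F3 | step 12 | (5R,6R)-5-ethenyl-5-methyl-6-(prop-1-en-2-yl)cyclohex-2-en-1-one | C=C[C@@]1(C)CC=CC(=O)[C@@H]1C(C)=C
F4 | step 12 | (5R,6R)-5-ethenyl-2-iodo-5-methyl-6-(prop-1-en-2-yl)cyclohex-2-en-1-one | C=C[C@@]1(C)CC=C(I)C(=O)[C@@H]1C(C)=C
F5 | step 12 | ethyl 2-[(4R,5R)-4-ethenyl-4-methyl-6-oxo-5-(prop-1-en-2-yl)cyclohex-1-en-1-yl]acetate | C=C[C@@]1(C)CC=C(CC(=O)OCC)C(=O)[C@@H]1C(C)=C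
F6 | step 12 | 8α-boryl ketone of the 5β-series before equilibration at C7 | C=C[C@@]1(C)C[C@@H](B2OC(C)(C)C(C)(C)O2)C(CC(=O)OCC)C(=O)[C@@H]1C(C)=C
F0 | step 13 | none | none
F7 | step 5 | rac-methyl 2-[(1R*,2R*)-2-ethenyl-2-methyl-6-oxocyclohexyl]prop-2-enoate (drawn as the 1R,2R enantiomer that is carried on) | C=C[C@@]1(C)CCCC(=O)[C@H]1C(=C)C(=O)OC
F8 | step 5 | (2R,3R)-2,3-bis(trimethylsilyloxy)butane | C[C@@H](O[Si](C)(C)C)[C@@H](C)O[Si](C)(C)C
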